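**Retrosynthetic overview**

1. The C3 stereocentre is set last: target 20 ⇐ catalytic enantioselective protonation of the per-silylated enol ether 18 ⇐ isoflavone 15 (1,4-reduction and O-silylation).
2. Rings A and C are made together: 15 ⇐ tetraketide lactone 11, by a one-flask Mg(OMe)2 biomimetic Claisen aromatisation (ring A) followed by C1 insertion and ring closure (ring C).
3. 11 ⇐ C-acylation of the dianion of triacetic acid lactone 9 with arylacetate 8.
4. 8 ⇐ aldehyde 1 by regioselective O-methylation, one-carbon homologation (TosMIC, Pinner) and Stille prenylation.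
5. Ring order: B is bought (from 1); A then C form in the same operation (step 6); no ring is made afterwards.

Assumption: 3-bromo-4,5-dihydroxybenzaldehyde (1) is bought as such (catalogue compound; otherwise one step from 5-bromovanillin with AlCl3/pyridine). Common reagents (MeI, TosMIC, LDA, L-Selectride and the like) are named in their step and not numbered.

**Route**

Step 1
Reactants: 1 3-bromo-4,5-dihydroxybenzaldehyde
Product: 2 3-bromo-5-hydroxy-4-methoxybenzaldehyde
Conditions: MeI (1.05 eq), Li2CO3 (1.5 eq), DMF, 45 °C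
Reagents that add atoms: iodomethane CI
Why: The 4-OH (para to CHO, ortho to Br) is much the more acidic phenol, so the weak base forms only that phenoxide and it alone is methylated (regioselective Williamson etherification, as in 4-O-alkylation of protocatechualdehydes).

Step 2
Reactants: 2 3-bromo-5-hydroxy-4-methoxybenzaldehyde
Product: 4 2-(3-bromo-5-hydroxy-4-methoxyphenyl)acetonitrile, via formamide adduct 3 (not isolated)
Conditions: TosMIC (1.3 eq), t-BuOK (3.3 eq), DME, −40 °C; then MeOH, 65 °C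
Reagents that add atoms: p-toluenesulfonylmethyl isocyanide Cc1ccc(cc1)S(=O)(=O)C[N+]#[C-]
Why: van Leusen reductive cyanation: the TosMIC anion adds to the aldehyde, the oxazoline opens to the N-(1-tosylalkenyl)formamide 3, and methanolysis (loss of methyl formate and sulfinate) gives the one-carbon-extended nitrile; the phenol only consumes one extra equivalent of base.

Step 3
Reactants: 4 2-(3-bromo-5-hydroxy-4-methoxyphenyl)acetonitrile
Product: 6 methyl 2-(3-bromo-5-hydroxy-4-methoxyphenyl)acetate, via imidate hydrochloride 5 (not isolated)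
Conditions: HCl (4 M in dioxane, 5 eq), MeOH, 0 °C → rt; then H2O, rt
Reagents that add atoms: methanol CO; water O
Why: Pinner reaction (nitrile → methyl imidate hydrochloride → ester on hydrolysis); the anhydrous HCl is used here, before the acid-sensitive prenyl group is present.

Step 4
Reactants: 6 methyl 2-(3-bromo-5-hydroxy-4-methoxyphenyl)acetate; 7 tributyl(3-methylbut-2-en-1-yl)stannane
Product: 8 methyl 2-[3-hydroxy-4-methoxy-5-(3-methylbut-2-en-1-yl)phenyl]acetate
Conditions: Pd(PPh3)4 (5 mol %), DMF, 100 °C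
Reagents that add atoms: none
Why: Stille coupling; the prenyl group is transferred at its unsubstituted terminus to give the linear prenyl arene, and the free phenol and ester are inert under these neutral conditions.

Step 5
Reactants: 8 methyl 2-[3-hydroxy-4-methoxy-5-(3-methylbut-2-en-1-yl)phenyl]acetate; 9 4-hydroxy-6-methyl-2H-pyran-2-one (triacetic acid lactone)
Product: 11 4-hydroxy-6-{3-[3-hydroxy-4-methoxy-5-(3-methylbut-2-en-1-yl)phenyl]-2-oxopropyl}-2H-pyran-2-one, via dilithiated lactone 10 (not isolated)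
Conditions: 9 (3 eq), LDA (6.2 eq), THF, −78 → −20 °C; then 8 added at −78 → −10 °C; AcOH, then 1 M HCl
Reagents that add atoms: none
Why: Claisen-type C-acylation of the 6-methyl carbanion of the lactone dianion by the methyl ester (the known acylation of the triacetic acid lactone dianion); excess dianion absorbs the phenol proton and the acidic β-dicarbonyl product and gives the tetraketide lactone.

Step 6 (key step)
Reactants: 11 4-hydroxy-6-{3-[3-hydroxy-4-methoxy-5-(3-methylbut-2-en-1-yl)phenyl]-2-oxopropyl}-2H-pyran-2-one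
Product: 15 5,7-dihydroxy-3-[3-hydroxy-4-methoxy-5-(3-methylbut-2-en-1-yl)phenyl]-4H-chromen-4-one, via methyl triketo ester 12 (not isolated), via deoxybenzoin 13 (not isolated), via enaminone 14 (not isolated)
Conditions: Mg(OMe)2 (8 eq), MeOH, 65 °C; AcOH to pH ≈ 7; Me2NCH(OMe)2 (5 eq), 60 °C; then 1 M HCl, 0 °C
Reagents that add atoms: N,N-dimethylformamide dimethyl acetal COC(OC)N(C)C
Why: Proposed new method: Mg2+-templated methanolysis opens the 2-pyranone to the chelated methyl 3,5,7-triketo ester 12, whose C6 carbanion attacks the ester carbonyl (6-exo Claisen) and the trione aromatises to acylphloroglucinol 13 (ring A); chelation in non-aqueous methoxide favours Claisen over aldol closure, as in the known conversions of tetraacetic acid lactone and 6-phenacyl-4-hydroxypyran-2-one into acylphloroglucinols; in the same flask the doubly activated benzylic CH2 is aminomethylenated to enaminone 14 and an ortho-phenol closes ring C by 6-endo addition–elimination of HNMe2; the closest known reaction types are the biomimetic polyketide Claisen cyclisation and the DMF-DMA deoxybenzoin → isoflavone annulation, merged here; no stereocentre is formed.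

Step 7
Reactants: 15 5,7-dihydroxy-3-[3-hydroxy-4-methoxy-5-(3-methylbut-2-en-1-yl)phenyl]-4H-chromen-4-one
Product: 18 trimethyl{[3-[4-methoxy-3-(3-methylbut-2-en-1-yl)-5-(trimethylsilyloxy)phenyl]-5,7-bis(trimethylsilyloxy)-2H-chromen-4-yl]oxy}silane, via tris-TMS isoflavone 16 (not isolated), via lithium enolate 17 (not isolated)
Conditions: HMDS (neat), TMSCl (5 mol %), 80 °C, evaporate; L-Selectride (1.15 eq), THF, −78 °C; TMSCl (1.5 eq), −78 → 0 °C; pentane, filter, high vacuum; used crude
Reagents that add atoms: hexamethyldisilazane C[Si](C)(C)N[Si](C)(C)C; chlorotrimethylsilane C[Si](C)(C)Cl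
Why: Phenol silylation, then conjugate (1,4) hydride reduction of the chromone by L-Selectride (the known isoflavone → isoflavanone reduction) and O-silylation of the only possible enolate give the TMS enol ether; no stereocentre yet.

Step 8
Reactants: 18 trimethyl{[3-[4-methoxy-3-(3-methylbut-2-en-1-yl)-5-(trimethylsilyloxy)phenyl]-5,7-bis(trimethylsilyloxy)-2H-chromen-4-yl]oxy}silane
Product: 20 (3S)-5,7-dihydroxy-3-[3-hydroxy-4-methoxy-5-(3-methylbut-2-en-1-yl)phenyl]-2,3-dihydro-4H-chromen-4-one, via (3S)-tris-TMS isoflavanone 19 (not isolated)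
Conditions: (R)-3,3′-bis(2,4,6-triisopropylphenyl)-BINOL N-triflyl thiophosphoramide (5 mol %), PhOH (1.1 eq), toluene, 0 °C → rt; then MeOH, citric acid, 0 °C
Reagents that add atoms: none
Why: Catalytic enantioselective protonation of a silyl enol ether (chiral N-triflyl thiophosphoramide as proton shuttle, phenol as stoichiometric proton and silyl acceptor): the chiral acid delivers H+ to the Re face of C3 (C4 > C2 > aryl clockwise), which creates the 3S centre; the non-basic medium and the buffered methanolysis of the three ArO–TMS groups avoid enolisation of the α-aryl ketone.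

**Compound list**

1 | 3-bromo-4,5-dihydroxybenzaldehyde | O=Cc1cc(O)c(O)c(Br)c1 | starting material
2 | 3-bromo-5-hydroxy-4-methoxybenzaldehyde | O=Cc1cc(O)c(OC)c(Br)c1 | intermediate
3 | N-[2-(3-bromo-5-hydroxy-4-methoxyphenyl)-1-tosylethenyl]formamide | O=CNC(=Cc1cc(O)c(OC)c(Br)c1)S(=O)(=O)c1ccc(C)cc1 | intermediate (not isolated)
4 | 2-(3-bromo-5-hydroxy-4-methoxyphenyl)acetonitrile | N#CCc1cc(O)c(OC)c(Br)c1 | intermediate
5 | methyl 2-(3-bromo-5-hydroxy-4-methoxyphenyl)acetimidate hydrochloride | COC(=[NH2+])Cc1cc(O)c(OC)c(Br)c1.[Cl-] | intermediate (not isolated)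
6 | methyl 2-(3-bromo-5-hydroxy-4-methoxyphenyl)acetate | COC(=O)Cc1cc(O)c(OC)c(Br)c1 | intermediate
7 | tributyl(3-methylbut-2-en-1-yl)stannane | CCCC[Sn](CCCC)(CCCC)CC=C(C)C | starting material
8 | methyl 2-[3-hydroxy-4-methoxy-5-(3-methylbut-2-en-1-yl)phenyl]acetate | COC(=O)Cc1cc(O)c(OC)c(CC=C(C)C)c1 | intermediate
9 | 4-hydroxy-6-methyl-2H-pyran-2-one (triacetic acid lactone) | CC1=CC(O)=CC(=O)O1 | starting material
10 | dilithio dianion of 9 (4-oxido, 6-CH2 carbanion) | [Li+].[Li+].[CH2-]C1=CC([O-])=CC(=O)O1 | intermediate (not isolated)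
11 | 4-hydroxy-6-{3-[3-hydroxy-4-methoxy-5-(3-methylbut-2-en-1-yl)phenyl]-2-oxopropyl}-2H-pyran-2-one | O=C(Cc1cc(O)c(OC)c(CC=C(C)C)c1)CC1=CC(O)=CC(=O)O1 | intermediate
12 | methyl 8-[3-hydroxy-4-methoxy-5-(3-methylbut-2-en-1-yl)phenyl]-3,5,7-trioxooctanoate | COC(=O)CC(=O)CC(=O)CC(=O)Cc1cc(O)c(OC)c(CC=C(C)C)c1 | intermediate (not isolated)
13 | 2-[3-hydroxy-4-methoxy-5-(3-methylbut-2-en-1-yl)phenyl]-1-(2,4,6-trihydroxyphenyl)ethan-1-one | O=C(Cc1cc(O)c(OC)c(CC=C(C)C)c1)c1c(O)cc(O)cc1O | intermediate (not isolated)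
14 | 3-(dimethylamino)-2-[3-hydroxy-4-methoxy-5-(3-methylbut-2-en-1-yl)phenyl]-1-(2,4,6-trihydroxyphenyl)prop-2-en-1-one | CN(C)C=C(C(=O)c1c(O)cc(O)cc1O)c1cc(O)c(OC)c(CC=C(C)C)c1 | intermediate (not isolated)
15 | 5,7-dihydroxy-3-[3-hydroxy-4-methoxy-5-(3-methylbut-2-en-1-yl)phenyl]-4H-chromen-4-one | COc1c(O)cc(cc1CC=C(C)C)C1=COc2cc(O)cc(O)c2C1=O | intermediate
16 | 3-[4-methoxy-3-(3-methylbut-2-en-1-yl)-5-(trimethylsilyloxy)phenyl]-5,7-bis(trimethylsilyloxy)-4H-chromen-4-one | COc1c(O[Si](C)(C)C)cc(cc1CC=C(C)C)C1=COc2cc(O[Si](C)(C)C)cc(O[Si](C)(C)C)c2C1=O | intermediate (not isolated)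
17 | lithium 3-[4-methoxy-3-(3-methylbut-2-en-1-yl)-5-(trimethylsilyloxy)phenyl]-5,7-bis(trimethylsilyloxy)-2H-chromen-4-olate | [Li+].COc1c(O[Si](C)(C)C)cc(cc1CC=C(C)C)C1=C([O-])c2c(O[Si](C)(C)C)cc(O[Si](C)(C)C)cc2OC1 | intermediate (not isolated)
18 | trimethyl{[3-[4-methoxy-3-(3-methylbut-2-en-1-yl)-5-(trimethylsilyloxy)phenyl]-5,7-bis(trimethylsilyloxy)-2H-chromen-4-yl]oxy}silane | COc1c(O[Si](C)(C)C)cc(cc1CC=C(C)C)C1=C(O[Si](C)(C)C)c2c(O[Si](C)(C)C)cc(O[Si](C)(C)C)cc2OC1 | intermediate
19 | (3S)-3-[4-methoxy-3-(3-methylbut-2-en-1-yl)-5-(trimethylsilyloxy)phenyl]-5,7-bis(trimethylsilyloxy)-2,3-dihydro-4H-chromen-4-one | COc1c(O[Si](C)(C)C)cc([C@H]2COc3cc(O[Si](C)(C)C)cc(O[Si](C)(C)C)c3C2=O)cc1CC=C(C)C | intermediate (not isolated)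
20 | (3S)-5,7-dihydroxy-3-[3-hydroxy-4-methoxy-5-(3-methylbut-2-en-1-yl)phenyl]-2,3-dihydro-4H-chromen-4-one | COc1c(O)cc([C@H]2COc3cc(O)cc(O)c3C2=O)cc1CC=C(C)C | target

**Step count and risks**

Total step count: 8. Longest linear sequence: 8 (1 → 20); 7 and 9 are bought.

The three steps most likely to fail:

Step 5 (acylation of the lactone dianion). The arylacetate has an acidic benzylic CH2, so proton transfer to the strongly basic dianion can compete with C-acylation and return the ester unchanged. Fallback, setting out from 8: silylate the phenol (TBSCl, imidazole) to the silyl ether ester F1, and reduce it at −78 °C (DIBAL-H) to the arylacetaldehyde F2. Addition of dianion 10 (carbonyl addition to an aldehyde outruns enolisation) gives the carbinol F3, and Dess–Martin oxidation gives the keto-pyranone F4. F4 is put into the step 6 conditions as it is; Mg(OMe)2/MeOH also cleaves the aryl silyl ether, so the sequence comes back to the route at 13.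

Step 6 (one-flask formation of rings A and C). The polyketone can close by aldol instead of Claisen, and the aminomethylenation may be slow or give O-methylation in the salt-laden methanol. Fallback, setting out from 8: hydroxymethylate at the benzylic carbon (paraformaldehyde, NaHCO3, DMSO) to the tropate-type ester F5, silylate both hydroxyls (TBSCl, imidazole) to F6, and acylate dianion 10 as in step 5 to obtain pyranone F7. Treatment with Mg(OMe)2/MeOH at 65 °C alone then closes ring A by Claisen cyclisation, removes the aryl silyl group, expels silanolate by E1cB and closes ring C by 6-endo oxa-Michael addition. This gives the racemic isoflavanone F8 in one operation without any C1 reagent. TMSOTf/Et3N converts F8 into 18, where it comes back to the route.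

Step 8 (enantioselective protonation). The ee may be only moderate (80–90 % expected from 2-arylcycloalkanone precedent, to be raised by recrystallisation), and the peri 5-OTMS group may erode it further. The catalyst antipode is assigned by analogy — the sense that gives (R)-2-arylcyclohexanones, which is the same in space as 3S here — and must be confirmed in the first run. Fallback, setting out from 15: protect the three phenols (MOMCl, NaH, DMF) to F9. Transfer hydrogenation with RuCl[(S,S)-TsDPEN](p-cymene), HCO2H/Et3N, EtOAc, 40 °C (conjugate reduction, then ketone reduction with dynamic kinetic resolution) gives the cis-(3S,4S)-isoflavan-4-ol F10; the (S,S) catalyst sets 4S and the cis preference sets 3S. Dess–Martin oxidation gives the (3S)-ketone F11 without touching C3, and brief HCl (cat.)/MeOH at 40 °C removes the MOM groups to give 20.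

**Further compounds**

F1 | step 5 | methyl 2-[3-(tert-butyldimethylsilyloxy)-4-methoxy-5-(3-methylbut-2-en-1-yl)phenyl]acetate | COC(=O)Cc1cc(O[Si](C)(C)C(C)(C)C)c(OC)c(CC=C(C)C)c1
F2 | step 5 | 2-[3-(tert-butyldimethylsilyloxy)-4-methoxy-5-(3-methylbut-2-en-1-yl)phenyl]acetaldehyde | O=CCc1cc(O[Si](C)(C)C(C)(C)C)c(OC)c(CC=C(C)C)c1
F3 | step 5 | 6-{3-[3-(tert-butyldimethylsilyloxy)-4-methoxy-5-(3-methylbut-2-en-1-yl)phenyl]-2-hydroxypropyl}-4-hydroxy-2H-pyran-2-one (racemic) | OC(Cc1cc(O[Si](C)(C)C(C)(C)C)c(OC)c(CC=C(C)C)c1)CC1=CC(O)=CC(=O)O1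
F4 | step 5 | 6-{3-[3-(tert-butyldimethylsilyloxy)-4-methoxy-5-(3-methylbut-2-en-1-yl)phenyl]-2-oxopropyl}-4-hydroxy-2H-pyran-2-one | O=C(Cc1cc(O[Si](C)(C)C(C)(C)C)c(OC)c(CC=C(C)C)c1)CC1=CC(O)=CC(=O)O1
F5 | step 6 | methyl 3-hydroxy-2-[3-hydroxy-4-methoxy-5-(3-methylbut-2-en-1-yl)phenyl]propanoate (racemic) | COC(=O)C(CO)c1cc(O)c(OC)c(CC=C(C)C)c1
F6 | step 6 | methyl 3-(tert-butyldimethylsilyloxy)-2-[3-(tert-butyldimethylsilyloxy)-4-methoxy-5-(3-methylbut-2-en-1-yl)phenyl]propanoate (racemic) | COC(=O)C(CO[Si](C)(C)C(C)(C)C)c1cc(O[Si](C)(C)C(C)(C)C)c(OC)c(CC=C(C)C)c1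
F7 | step 6 | 6-{4-(tert-butyldimethylsilyloxy)-3-[3-(tert-butyldimethylsilyloxy)-4-methoxy-5-(3-methylbut-2-en-1-yl)phenyl]-2-oxobutyl}-4-hydroxy-2H-pyran-2-one (racemic) | O=C(CC1=CC(O)=CC(=O)O1)C(CO[Si](C)(C)C(C)(C)C)c1cc(O[Si](C)(C)C(C)(C)C)c(OC)c(CC=C(C)C)c1
F8 | step 6 | rac-5,7-dihydroxy-3-[3-hydroxy-4-methoxy-5-(3-methylbut-2-en-1-yl)phenyl]-2,3-dihydro-4H-chromen-4-one | COc1c(O)cc(C2COc3cc(O)cc(O)c3C2=O)cc1CC=C(C)C
F9 | step 8 | 5,7-bis(methoxymethoxy)-3-[4-methoxy-3-(methoxymethoxy)-5-(3-methylbut-2-en-1-yl)phenyl]-4H-chromen-4-one | COCOc1cc(OCOC)c2c(c1)OC=C(C2=O)c1cc(OCOC)c(OC)c(CC=C(C)C)c1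
F10 | step 8 | (3S,4S)-5,7-bis(methoxymethoxy)-3-[4-methoxy-3-(methoxymethoxy)-5-(3-methylbut-2-en-1-yl)phenyl]chroman-4-ol (cis) | COc1c(OCOC)cc([C@H]2COc3cc(OCOC)cc(OCOC)c3[C@H]2O)cc1CC=C(C)C
F11 | step 8 | (3S)-5,7-bis(methoxymethoxy)-3-[4-methoxy-3-(methoxymethoxy)-5-(3-methylbut-2-en-1-yl)phenyl]-2,3-dihydro-4H-chromen-4-one | COc1c(OCOC)cc([C@H]2COc3cc(OCOC)cc(OCOC)c3C2=O)cc1CC=C(C)C
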